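Readings and results are simulated for an exercise; the scatter is artificial.

Look for more G than the Q charged and the runs refuse it. At 20.0 min Sunday's run reads 51% and Wednesday's 51% on 0.50 equiv of Q, and Tuesday's reads 74% on 0.75 equiv; each lies within a scatter of 1.5 percentage points of the Q charge, counted in percent of the X charged.

| setting | Sunday's | Wednesday's | Tuesday's | flask |
|---|---|---|---|---|
| X | 0.70 M | 1.1 M | 0.50 M | 0.50 M |
| E | 1.2 equiv | 1.2 equiv | 1.2 equiv | 1.20 equiv |
| Q | 0.50 equiv | 0.50 equiv | 0.75 equiv | 0.500 equiv |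
| remark | run made earlier | run made earlier | run made earlier |  |
| time |  |  |  | 2.0 h |

| run | time / min | G / % | Z / % |
|---|---|---|---|
| Sunday's | 8.00 | 51 | 17 |
| Sunday's | 12.0 | 54 | 17 |
| Sunday's | 20.0 | 51 | 12 |
| Sunday's | 40.0 | 50 | 12 |
| Sunday's | 60.0 | 52 | 6 |
| Sunday's | 90.0 | 50 | 8 |
| Wednesday's | 6.00 | 49 | 21 |
| Wednesday's | 20.0 | 51 | 15 |
| Wednesday's | 30.0 | 50 | 10 |
| Wednesday's | 50.0 | 50 | 10 |
| Wednesday's | 80.0 | 51 | 6 |
| Wednesday's | 90.0 | 47 | 6 |
| Tuesday's | 20.0 | 74 | 7 |
| Tuesday's | 40.0 | 76 | 6 |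
| Tuesday's | 60.0 | 75 | 3 |
| Tuesday's | 80.0 | 76 | 4 |
| Tuesday's | 90.0 | 77 | 4 |

(each reading ± 1.5 percentage points)

- share of G in G plus Z at 5.0 s
- share of G in G plus Z at 3.0 min
- share of G in G plus Z at 2.0 h
- which of G and Z there is more of at 2.0 h

- the numbers in the tables scatter with a standard deviation of 1.5 points

Build the new flask one process at a time. Start with the main step, X going to G at the expense of Q, and write the balance of Q, the limiting reagent here, since its 0.500 equiv is less than the one equivalent of X: G made plus Q left equals Q charged. In this flask the Q charge is 50.0% of the X charged; call that the Q ceiling. In this first sketch Z has no place and the share of G stands at 100%.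

Now add Z. The X above the ceiling is 50.0%, and part of it shows up as Z in the runs with the same Q charge: the 20.0 min readings of Sunday's and Wednesday's runs average 13.5%. Held there, Z pulls the share down to 78.7%.

Then add the slow fall of Z. By 90.0 min those two runs average 7.00%. Carry the same ratio of decline on to 2.0 h and Z reaches 5.28%, so my share is 90.4%, with G ahead. Offer no figure of your own for 5.0 s or 3.0 min: the first sample of Wednesday's run, at 6.00 min, comes later than both. The first samples of Sunday's and Tuesday's runs come later still.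

The forecast gave 72% (range 40% to 97%) at 5.0 s, 70.5% (65% to 77%) at 3.0 min and 90% (85% to 96%) at 2.0 h, with G ahead, starting from “G plateaus at the Q charge”.

The flask gives 60.2%, 81.1% and 88.9%, with G ahead at 50.0% against 6.25% of Z.

    X → D (k = 0.0113 s⁻¹)
    E + D ⇌ Z (K = 0.880 L mol⁻¹, k = 0.483 L mol⁻¹ s⁻¹)
    Q + D → G (k = 0.787 L mol⁻¹ s⁻¹)
    E + Z → J (k = 7.82 × 10⁻⁴ L mol⁻¹ s⁻¹)

G in this flask stands at 50.0% at 2.00 h, level with the Q ceiling, with Q at 0% of its charge. Now cut Q to 0.300 equiv and hold the other charges. The ceiling drops to 30.0%, the X above it grows to 70.0%, and scaling the reckoned Z by that remainder gives 7.40%, a share of 80.2%. That neighbouring flask gives G 30.0%, a share of 78.0% and Z 8.47% at 2.00 h.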